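**Plan**
1. Locants: pyran O1, C2 (=CH2), C3 (OH), C4, C5 (Br), C6 (Me2). The carbocycle runs C1' (on C3) to C6', with C4' (Cl, CH3) and C5' (Br).
2. Cuts, in retrosynthetic order: C2=CH2 (lactone methylenation); C4'–Cl and C5'–Br (back to a C4'=C5' alkene); O1–C2 and C5–Br (δ-lactone back to a γ-lactone on O5); C4'–CH3; C5'=C6' and C1'–C2' (enone annulation); both C6–CH3 bonds.
3. Enabling feature: the carbocycle hangs by C1' on the fully substituted carbinol C3 of the pyran. C4' and C5' carry what a C4' ketone and a C5'=C6' alkene can deliver, so C1'–C6' is the CH2–CHO arm of an aldehyde. Its other carbons C2–C3–C4–C5–C6 are C7–C1–C6–C5–C4 of (−)-quinic acid, and the arm is quinic C2–C3. C3 is already correct, and an oxygen stands where the C5 bromine must end.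
4. Forward order: the quinic cyclohexane is cut open and only the γ-lactone stays. The carbocycle closes in step 9, the γ-lactone is exchanged for the δ-lactone (pyran ring) in steps 12–16, the ring halogens follow, and methylenation comes last.
5. Stereochemistry: C3 is quinic C1, untouched. C5 is quinic C5 after two inversions (epoxide, then bromide). C1' comes from the amine catalyst. C4' and C5' come from a catalyst-controlled epoxidation relayed by anti opening and a bromonium shift.

Key step: step 9

Assumption: quinic acid locants are used for 1–7 and target locants afterwards. C4 of 6 and 7 is drawn for equatorial attack and is erased in step 5, so either epimer serves. The aminal carbon of 11 and the carbinol carbon of 15 are left undefined.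

Step 1
Reactants: 1 (−)-quinic acid
Product: 2 quinide (quinic acid 1,5-lactone; free OH at C1 C3 C4)
Conditions: p-TsOH·H2O (cat.), PhMe/DMF, reflux, Dean–Stark
Reagents that add atoms: none
Why: Acid-catalysed lactonisation; only the C5 hydroxyl is cis to the carboxyl group, so the bicyclic γ-lactone should form with all stereocentres untouched and mask C7 and O5 together.

Step 2
Reactants: 2 quinide
Product: 3 3-O-TBS-quinide
Conditions: TBSCl (1.1 equiv), imidazole, DMF, 0 °C
Reagents that add atoms: tert-butyldimethylsilyl chloride, CC(C)(C)[Si](C)(C)Cl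
Why: Selective silylation; in the lactone chair C3–OH is equatorial and open, C4–OH is axial and C1–OH is tertiary, so one equivalent of reagent should take C3–OH.

Step 3
Reactants: 3 3-O-TBS-quinide
Product: 4 3-O-TBS-4-oxoquinide
Conditions: Dess–Martin periodinane, CH2Cl2, 0 °C → rt
Reagents that add atoms: none
Why: Dess–Martin oxidation of the only secondary alcohol; the tertiary C1–OH is inert and the mild medium spares the centres next to the new ketone.

Step 4
Reactants: 4 3-O-TBS-4-oxoquinide; 5 methylmagnesium bromide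
Product: 6 3-O-TBS-4-C-methylquinide (C4: OH axial and cis to O3; CH3 equatorial)
Conditions: MeMgBr (2.3 equiv), THF, −78 °C; aq. work-up
Reagents that add atoms: methylmagnesium bromide (5), C[Mg]Br
Why: Grignard 1,2-addition; the first equivalent turns C1–OH into an alkoxide that deactivates the neighbouring lactone carbonyl, and the second adds to the doubly α-oxygenated, far more electrophilic ketone.

Step 5
Reactants: 6 3-O-TBS-4-C-methylquinide
Product: 8 (3R,5R)-5-acetyl-3-hydroxy-3-(2-oxoethyl)oxolan-2-one, via triol lactone 7 (not isolated)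
Conditions: 48 % aq. HF, MeCN, 0 °C → rt; NaHCO3 to pH 6–7; NaIO4, H2O, 0 °C
Reagents that add atoms: none
Why: Fluoride desilylation followed by periodate glycol cleavage; cutting C3–C4 of the secondary/tertiary diol gives an aldehyde at quinic C3 and a methyl ketone at quinic C4, so the two new carbonyl groups are differentiated from the start.

Step 6
Reactants: 8 keto aldehyde lactone
Product: 9 (3R,5R)-5-acetyl-3-(2,2-dimethoxyethyl)-3-hydroxyoxolan-2-one
Conditions: HC(OMe)3, PPTS (cat.), MeOH, 0 °C → rt
Reagents that add atoms: trimethyl orthoformate, COC(OC)OC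
Why: Chemoselective acetalisation; the unhindered aldehyde should react much faster than the α-acyloxy methyl ketone, which is deactivated towards oxocarbenium formation.

Step 7
Reactants: 9 acetal ketone; 5 methylmagnesium bromide
Product: 10 (3R,5R)-3-(2,2-dimethoxyethyl)-3-hydroxy-5-(2-hydroxypropan-2-yl)oxolan-2-one
Conditions: MeMgBr (2.2 equiv), THF, −78 °C; aq. work-up
Reagents that add atoms: methylmagnesium bromide (5), C[Mg]Br
Why: Grignard addition to the activated ketone completes C6 with no new stereocentre; the low temperature guards C5 against enolisation, and the γ-lactone on the secondary oxygen remains the more stable lactone isomer.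

Step 8
Reactants: 10 diol acetal
Product: 12 (3R,5R)-3-(2-oxoethyl)-3-(triethylsilyloxy)-5-[2-(triethylsilyloxy)propan-2-yl]oxolan-2-one, via lutidinium salt 11 (not isolated)
Conditions: TESOTf (4 equiv), 2,6-lutidine (6 equiv), CH2Cl2, 0 °C; then H2O
Reagents that add atoms: triethylsilyl triflate, CC[Si](CC)(CC)OS(=O)(=O)C(F)(F)F; water, O
Why: Silyl triflate silylation of both tertiary alcohols; the same reagent pair turns an aldehyde-derived acetal into an N-(α-methoxyalkyl)lutidinium salt that water hydrolyses to the aldehyde (a known near-neutral acetal cleavage), so no acid meets the new silyl ethers.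

Step 9
Reactants: 12 lactone aldehyde; 13 methyl vinyl ketone
Product: 16 (4S)-4-[(3R,5R)-2-oxo-3-(triethylsilyloxy)-5-{2-(triethylsilyloxy)propan-2-yl}oxolan-3-yl]cyclohex-2-en-1-one, via keto aldehyde 14 (not isolated), via ketol 15 (not isolated)
Conditions: 13 (2 equiv), (R)-α,α-diphenylprolinol TMS ether (20 mol %), ethyl 3,4-dihydroxybenzoate (20 mol %), CH2Cl2 (concentrated), 4 °C; volatiles off; LiOH (0.5 equiv), i-PrOH, rt
Reagents that add atoms: methyl vinyl ketone (13), C=CC(C)=O
Why: The amine condenses with 12 to the E-enamine, whose C1' adds to the terminus of 13 (enamine Michael addition of an aldehyde to an enone, known for diarylprolinol ethers; forms C1'–C2'), and hydrolysis frees keto aldehyde 14 and the catalyst. Lithium hydroxide then enolises the methyl ketone towards C5', which attacks the aldehyde carbon C6' in a 6-(enolendo)-exo-trig aldol to ketol 15, and E1cB loss of water gives enone 16, the sequence established for 4-alkylcyclohexenones. C1' is the only new stereocentre that is kept: the diphenyl(silyloxy)methyl group blocks one enamine face, and the R catalyst exposes the face that leads to (R)-14 and hence (1'S)-16, while the carbinol centre of 15 disappears. Site selectivity is built into the substrate, because quaternary C3 leaves C1' as the only enolisable position of the aldehyde, the lactone has no α-hydrogen, and only the methyl enolate of the ketone can reach the aldehyde through a six-membered ring. The α-branched aldehyde 14 re-forms an enamine only slowly, which should protect C1' until the ring is closed.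

Step 10
Reactants: 16 enone
Product: 18 enol triflate (C4'–OTf; C4'=C5'; 1'S), via lithium enolate 17 (not isolated)
Conditions: L-Selectride (1.05 equiv), THF, −78 °C; Comins' reagent, −78 → 0 °C
Reagents that add atoms: N-(5-chloro-2-pyridyl)bis(trifluoromethanesulfonimide), FC(F)(F)S(=O)(=O)N(c1ccc(Cl)cn1)S(=O)(=O)C(F)(F)F
Why: Conjugate hydride reduction with in-place O-triflation of the enolate; trapping fixes the double bond at C4'=C5', whereas the free 4-substituted cyclohexanone would be locally symmetric and would lose the stereogenicity of C1'.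

Step 11
Reactants: 18 enol triflate; 5 methylmagnesium bromide
Product: 19 (3R,5R)-3-[(1S)-4-methylcyclohex-3-en-1-yl]-3-(triethylsilyloxy)-5-[2-(triethylsilyloxy)propan-2-yl]oxolan-2-one
Conditions: MeMgBr (1.3 equiv), Fe(acac)3 (5 mol %), THF/NMP, −30 °C
Reagents that add atoms: methylmagnesium bromide (5), C[Mg]Br
Why: Iron-catalysed cross-coupling of an alkenyl triflate with a Grignard reagent; it is fast enough at −30 °C that esters, and here a hindered lactone, are left alone.

Step 12
Reactants: 19 bis-silyl ether
Product: 20 (3R,5R)-5-(2-hydroxypropan-2-yl)-3-[(1S)-4-methylcyclohex-3-en-1-yl]-3-(triethylsilyloxy)oxolan-2-one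
Conditions: PPTS (cat.), MeOH/CH2Cl2, 0 °C
Reagents that add atoms: none
Why: Selective acid methanolysis of a silyl ether; the dimethylcarbinyl oxygen at C6 is more basic and less crowded than O3, which sits next to the carbonyl group and the cyclohexenyl ring, so both effects favour loss of the C6 silyl group only.

Step 13
Reactants: 20 hydroxy lactone
Product: 22 methyl (2R,4R)-4,5-dihydroxy-5-methyl-2-[(1S)-4-methylcyclohex-3-en-1-yl]-2-(triethylsilyloxy)hexanoate, via potassium carboxylate 21 (not isolated)
Conditions: KOH (1.05 equiv), THF/MeOH/H2O, rt; evaporate; MeI, DMF, 0 °C; used at once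
Reagents that add atoms: potassium hydroxide, [K+].[OH-]; methyl iodide, CI
Why: Saponification and carboxylate O-alkylation; the lactone is opened irreversibly as its salt and esterified without ever passing through the free hydroxy acid, which avoids acid-catalysed re-lactonisation.

Step 14
Reactants: 22 dihydroxy ester
Product: 24 methyl (2R)-3-[(2S)-3,3-dimethyloxiran-2-yl]-2-[(1S)-4-methylcyclohex-3-en-1-yl]-2-(triethylsilyloxy)propanoate, via mesylate 23 (not isolated)
Conditions: MsCl (1.1 equiv), Et3N, CH2Cl2, −20 °C; then K2CO3, MeOH, 0 °C → rt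
Reagents that add atoms: none
Why: Selective mesylation of the secondary alcohol, then Williamson-type 3-exo-tet closure by the tertiary C6 alkoxide; this is the first inversion at C5 (R to S).

Step 15
Reactants: 24 epoxy ester
Product: 25 methyl (2R,4R)-4-bromo-5-hydroxy-5-methyl-2-[(1S)-4-methylcyclohex-3-en-1-yl]-2-(triethylsilyloxy)hexanoate
Conditions: Li2NiBr4, THF, 0 °C → rt; pH 7 buffer
Reagents that add atoms: dilithium tetrabromonickelate, [Li+].[Li+].[Ni+2].[Br-].[Br-].[Br-].[Br-]
Why: SN2 opening of a trisubstituted epoxide by a soft, non-acidic bromide source at the less substituted carbon; this is the second inversion at C5, so bromine ends where the quinic oxygen stood.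

Step 16
Reactants: 25 bromohydrin ester
Product: 26 (3R,5R)-5-bromo-6,6-dimethyl-3-[(1S)-4-methylcyclohex-3-en-1-yl]-3-(triethylsilyloxy)oxan-2-one
Conditions: CSA (10 mol %), PhMe, 4 Å MS, 50 °C
Reagents that add atoms: none
Why: Acid-catalysed δ-lactonisation helped by the quaternary centres at C3 and C6; acid is chosen because base would send the bromohydrin back to the epoxide.

Step 17
Reactants: 26 bromo δ-lactone
Product: 27 (4'S,5'R)-4',5'-epoxide of 26 (oxygen on the ring face opposite the C1' substituent; CH3 cis to it)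
Conditions: D-fructose-derived Shi ketone (30 mol %), Oxone, K2CO3, Bu4NHSO4, MeCN/DMM/aq. borate–EDTA buffer, 0 °C
Reagents that add atoms: potassium peroxymonosulfate (Oxone), [K+].OOS(=O)(=O)[O-]
Why: Shi epoxidation of a trisubstituted alkene; the remote C1' centre offers no bias, so the chiral dioxirane picks the face, and the spiro transition-state model (same sense as for 1-substituted cyclohexenes) predicts the 4'S,5'R epoxide.

Step 18
Reactants: 27 ring epoxide
Product: 28 (4'R,5'R)-4'-bromo-5'-hydroxy compound (C4'–Br and C5'–OH both axial)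
Conditions: 48 % aq. HBr (1.2 equiv), CH2Cl2, −20 °C, brief
Reagents that add atoms: hydrogen bromide, Br
Why: Acid-promoted epoxide opening; for this epoxide face the trans-diaxial (Fürst–Plattner) path and the Markovnikov preference both point to C4', so bromide should enter there with inversion and leave C5'–OH anti-periplanar to C4'–Br.

Step 19
Reactants: 28 ring bromohydrin
Product: 31 (3R,5R)-5-bromo-3-[(1'S,4'S,5'S)-5'-bromo-4'-chloro-4'-methylcyclohexyl]-6,6-dimethyl-3-(triethylsilyloxy)oxan-2-one, via alkoxyiminium chloride 29 (not isolated), via bromonium chloride 30 (not isolated)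
Conditions: 1-chloro-N,N,2-trimethylprop-1-en-1-amine (1.3 equiv), Bu4NCl, CH2Cl2, 0 °C → rt
Reagents that add atoms: 1-chloro-N,N,2-trimethylprop-1-en-1-amine, CC(C)=C(Cl)N(C)C
Why: Neutral alcohol activation followed by neighbouring-group participation (the known generation of bromonium ions from activated β-bromo alcohols); the anti-periplanar C4'–Br expels the amide from C5' with inversion to give 30 on the face cis to the C1' substituent, and chloride opens it at the more substituted C4' from the other face, which moves bromine to C5' and leaves both halogens equatorial and trans.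

Step 20
Reactants: 31 bromochloro δ-lactone
Product: 32 3-O-triethylsilyl ether of the target
Conditions: Tebbe reagent (1.5 equiv), pyridine (cat.), THF/PhMe, −40 → 0 °C; aq. NaOH
Reagents that add atoms: Tebbe reagent, C[Al-]1(C)C[Ti](C2C=CC=C2)(C2C=CC=C2)[Cl+]1
Why: Tebbe methylenation of a lactone carbonyl to the exocyclic enol ether; the reagent is non-basic and works cold, alkyl halides and silyl ethers are tolerated, and quaternary C3 rules out migration of the double bond into the ring.

Step 21
Reactants: 32 silyl ether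
Product: 33 (3R,5R)-5-bromo-3-[(1S,3S,4S)-3-bromo-4-chloro-4-methylcyclohexyl]-6,6-dimethyl-2-methylideneoxan-3-ol (target)
Conditions: TBAF (1.1 equiv), THF, 0 °C, short
Reagents that add atoms: none
Why: Fluoride desilylation; the medium is free of acid, so the enol ether survives, and the labile TES group allows a short cold exposure that should not trigger elimination of the halides.

**Compound list**
1 | (−)-quinic acid | O[C@@]1(C(=O)O)C[C@@H](O)[C@@H](O)[C@H](O)C1 | starting material
2 | quinide | O[C@@]1(C(=O)O2)C[C@@H](O)[C@@H](O)[C@H]2C1 | intermediate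
3 | 3-O-TBS-quinide | O[C@@]1(C(=O)O2)C[C@@H](O[Si](C)(C)C(C)(C)C)[C@@H](O)[C@H]2C1 | intermediate
4 | 3-O-TBS-4-oxoquinide | O[C@@]1(C(=O)O2)C[C@@H](O[Si](C)(C)C(C)(C)C)C(=O)[C@H]2C1 | intermediate
5 | methylmagnesium bromide | C[Mg]Br | starting material
6 | 3-O-TBS-4-C-methylquinide | O[C@@]1(C(=O)O2)C[C@@H](O[Si](C)(C)C(C)(C)C)[C@@](C)(O)[C@H]2C1 | intermediate
7 | 4-C-methylquinide (triol lactone, not isolated) | O[C@@]1(C(=O)O2)C[C@@H](O)[C@@](C)(O)[C@H]2C1 | intermediate
8 | (3R,5R)-5-acetyl-3-hydroxy-3-(2-oxoethyl)oxolan-2-one | O=C1O[C@@H](C(C)=O)C[C@@]1(O)CC=O | intermediate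
9 | (3R,5R)-5-acetyl-3-(2,2-dimethoxyethyl)-3-hydroxyoxolan-2-one | O=C1O[C@@H](C(C)=O)C[C@@]1(O)CC(OC)OC | intermediate
10 | (3R,5R)-3-(2,2-dimethoxyethyl)-3-hydroxy-5-(2-hydroxypropan-2-yl)oxolan-2-one | O=C1O[C@@H](C(C)(C)O)C[C@@]1(O)CC(OC)OC | intermediate
11 | bis-TES N-(1-methoxyalkyl)-2,6-lutidinium triflate (not isolated) | O=C1O[C@@H](C(C)(C)O[Si](CC)(CC)CC)C[C@@]1(O[Si](CC)(CC)CC)CC(OC)[n+]1c(C)cccc1C.[O-]S(=O)(=O)C(F)(F)F | intermediate
12 | lactone aldehyde (precursor of the key step) | O=C1O[C@@H](C(C)(C)O[Si](CC)(CC)CC)C[C@@]1(O[Si](CC)(CC)CC)CC=O | intermediate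
13 | methyl vinyl ketone | C=CC(C)=O | starting material
14 | (2R)-5-oxo-2-lactonylhexanal (keto aldehyde, not isolated) | O=C1O[C@@H](C(C)(C)O[Si](CC)(CC)CC)C[C@@]1(O[Si](CC)(CC)CC)[C@H](C=O)CCC(C)=O | intermediate
15 | 3-hydroxy-4-lactonylcyclohexanone (ketol, not isolated) | O=C1O[C@@H](C(C)(C)O[Si](CC)(CC)CC)C[C@@]1(O[Si](CC)(CC)CC)[C@H]1CCC(=O)CC1O | intermediate
16 | (4S)-4-lactonylcyclohex-2-enone (product of the key step) | O=C1O[C@@H](C(C)(C)O[Si](CC)(CC)CC)C[C@@]1(O[Si](CC)(CC)CC)[C@@H]1C=CC(=O)CC1 | intermediate
17 | lithium C4'=C5' enolate (not isolated) | O=C1O[C@@H](C(C)(C)O[Si](CC)(CC)CC)C[C@@]1(O[Si](CC)(CC)CC)[C@H]1CCC([O-])=CC1.[Li+] | intermediate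
18 | C4' enol triflate | O=C1O[C@@H](C(C)(C)O[Si](CC)(CC)CC)C[C@@]1(O[Si](CC)(CC)CC)[C@H]1CCC(OS(=O)(=O)C(F)(F)F)=CC1 | intermediate
19 | 4-methylcyclohex-3-enyl γ-lactone, bis-TES | O=C1O[C@@H](C(C)(C)O[Si](CC)(CC)CC)C[C@@]1(O[Si](CC)(CC)CC)[C@H]1CCC(C)=CC1 | intermediate
20 | γ-lactone with free C6–OH | O=C1O[C@@H](C(C)(C)O)C[C@@]1(O[Si](CC)(CC)CC)[C@H]1CCC(C)=CC1 | intermediate
21 | potassium dihydroxy carboxylate (not isolated) | [K+].[O-]C(=O)[C@@](O[Si](CC)(CC)CC)(C[C@@H](O)C(C)(C)O)[C@H]1CCC(C)=CC1 | intermediate
22 | dihydroxy methyl ester | COC(=O)[C@@](O[Si](CC)(CC)CC)(C[C@@H](O)C(C)(C)O)[C@H]1CCC(C)=CC1 | intermediate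
23 | C5 mesylate (not isolated) | COC(=O)[C@@](O[Si](CC)(CC)CC)(C[C@@H](OS(C)(=O)=O)C(C)(C)O)[C@H]1CCC(C)=CC1 | intermediate
24 | C5–C6 epoxy ester | COC(=O)[C@@](O[Si](CC)(CC)CC)(C[C@@H]1OC1(C)C)[C@H]1CCC(C)=CC1 | intermediate
25 | C5 bromohydrin ester | COC(=O)[C@@](O[Si](CC)(CC)CC)(C[C@@H](Br)C(C)(C)O)[C@H]1CCC(C)=CC1 | intermediate
26 | bromo δ-lactone | O=C1OC(C)(C)[C@H](Br)C[C@@]1(O[Si](CC)(CC)CC)[C@H]1CCC(C)=CC1 | intermediate
27 | (4'S,5'R)-ring epoxide | O=C1OC(C)(C)[C@H](Br)C[C@@]1(O[Si](CC)(CC)CC)[C@H]1CC[C@]2(C)O[C@@H]2C1 | intermediate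
28 | (4'R,5'R)-4'-bromo-5'-ol | O=C1OC(C)(C)[C@H](Br)C[C@@]1(O[Si](CC)(CC)CC)[C@H]1CC[C@@](C)(Br)[C@H](O)C1 | intermediate
29 | C5' alkoxyiminium chloride (not isolated) | O=C1OC(C)(C)[C@H](Br)C[C@@]1(O[Si](CC)(CC)CC)[C@H]1CC[C@@](C)(Br)[C@H](OC(C(C)C)=[N+](C)C)C1.[Cl-] | intermediate
30 | C4'–C5' bromonium chloride (not isolated) | O=C1OC(C)(C)[C@H](Br)C[C@@]1(O[Si](CC)(CC)CC)[C@H]1CC[C@@]2(C)[Br+][C@H]2C1.[Cl-] | intermediate
31 | bromochloro δ-lactone | O=C1OC(C)(C)[C@H](Br)C[C@@]1(O[Si](CC)(CC)CC)[C@H]1CC[C@](C)(Cl)[C@@H](Br)C1 | intermediate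
32 | target 3-O-TES ether | C=C1OC(C)(C)[C@H](Br)C[C@@]1(O[Si](CC)(CC)CC)[C@H]1CC[C@](C)(Cl)[C@@H](Br)C1 | intermediate
33 | CNP0106480.1 | C=C1OC(C)(C)[C@H](Br)C[C@@]1(O)[C@H]1CC[C@](C)(Cl)[C@@H](Br)C1 | target

Total step count: 21. Longest linear sequence: 21 steps (1 → 33).

**Steps most likely to fail**

Step 19, regiochemistry of the bromonium opening. Chloride may follow the trans-diaxial path and enter at C5' instead of C4', or the ion may lose a proton. The fallback sets out from 28. The diaxial capture is accepted, and the diaxial (4'R,5'R)-4'-bromo-5'-chloride F1 is isolated. It is then heated in toluene or acetonitrile. The known diaxial-to-diequatorial rearrangement of vicinal dihalides exchanges the two halogens across the C4'–C5' bond. Chlorine then ends equatorial on the tertiary carbon and bromine equatorial on C5'. The route is rejoined at 31.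

Step 9, slow bond formation at the neopentyl-type enamine carbon. β-Elimination of the C3 silyloxy group, polymerisation of 13, or a mismatch between catalyst and C3 could then lower the facial selectivity. The fallback sets out from 12, which is condensed with a full equivalent of pyrrolidine over molecular sieves to the E-enamine F2. Stork enamine addition to 13 in acetonitrile gives the 2-(pyrrolidin-1-yl)dihydropyran F3. Buffered hydrolysis (aq. AcOH/NaOAc) releases 14, and LiOH in i-PrOH closes it. Facial control then rests on C3 alone, and the C1' epimers are separated at the enone stage. The route is rejoined at 16.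

Step 17, poor facial selectivity of the epoxidation of an all-alkyl cyclic alkene. The fallback sets out from 26 and replaces catalyst control by substrate-based sorting. m-CPBA gives 27 together with the diastereomeric epoxide F4, which has oxygen cis to the C1' substituent. The mixture is treated with HBr as in step 18. Under these conditions 27 opens at C4' to 28, whereas F4 opens along its own diaxial path at C5' to the regioisomeric bromohydrin F5. The two bromohydrins are constitutional isomers and are separated by chromatography. Zinc in acetic acid returns F5 to 26 for another pass. The route is rejoined at 28.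

**Further compounds**
F1 | step 19 | diaxial (4'R,5'R)-4'-bromo-5'-chloro δ-lactone | O=C1OC(C)(C)[C@H](Br)C[C@@]1(O[Si](CC)(CC)CC)[C@H]1CC[C@@](C)(Br)[C@H](Cl)C1
F2 | step 9 | E-pyrrolidine enamine of 12 | O=C1O[C@@H](C(C)(C)O[Si](CC)(CC)CC)C[C@@]1(O[Si](CC)(CC)CC)/C=C/N1CCCC1
F3 | step 9 | 6-methyl-2-(pyrrolidin-1-yl)-3-lactonyl-3,4-dihydro-2H-pyran (wanted C1' epimer drawn) | O=C1O[C@@H](C(C)(C)O[Si](CC)(CC)CC)C[C@@]1(O[Si](CC)(CC)CC)[C@H]1CC=C(C)OC1N1CCCC1
F4 | step 17 | (4'R,5'S)-ring epoxide, oxygen cis to the C1' substituent | O=C1OC(C)(C)[C@H](Br)C[C@@]1(O[Si](CC)(CC)CC)[C@H]1CC[C@@]2(C)O[C@H]2C1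
F5 | step 17 | diaxial 5'-bromo-4'-hydroxy regioisomer | O=C1OC(C)(C)[C@H](Br)C[C@@]1(O[Si](CC)(CC)CC)[C@H]1CC[C@@](C)(O)[C@H](Br)C1
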